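**Plan**

- Numbering: dihydrobenzofuran 1 is O1, C2, C3, C3a, C7a fused to ring A (styryl on C4, OH on C6); dihydrobenzofuran 2 is O1', C2', C3', C3a', C7a' fused to ring B (C5' bonded to C3, OH on C7').
- Enabling feature: dihydrobenzofuran 2 is a phenylcoumaran on ring B, with O1' para to C5' and flanked by the oxygenated C7' and by C3a'. It is the ring a 4-hydroxystilbene radical lays across the oxygen and the one free ortho carbon of an ortho-alkoxyphenol.
- Retrosynthetic cuts, in order: C4–vinyl (Heck); C3'–C3a' and O1'–C2' (oxidative coupling with pterostilbene); C2–C3 (carbene C–H insertion); C3–ring B (aryl Grignard plus ring A aldehyde).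
- Forward: ring A aldehyde, diaryl ketone, hydrazone, dihydrobenzofuran 1 (cis, then trans), dihydrobenzofuran 2 by Ag2O coupling, then demethylation, acetylation, Heck styrylation, deacetylation. Bromine stays on C4 through the coupling and the BBr3 step, so no stilbene lies next to an acid-labile benzylic C–O bond.
- Stereochemistry: C3 (S) from the chiral dirhodium carboxylate; C2 (S) by acid equilibration to trans; C3' unbiased and C2' trans to it by reversible quinone methide closure, the (2'R,3'R) diastereomer being separated; E-alkene from the Heck step.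

Key step: step 10

Rh2(PTAD)4, dirhodium tetrakis[(1-adamantyl)(phthalimido)acetate], is used as the antipode that delivers C3 (S) in step 8.

**Route**

Step 1
Reactants: 1 1-bromo-3,5-dimethoxybenzene
Product: 3 2-bromo-4,6-dimethoxybenzaldehyde, via aryl iminium salt 2 (not isolated)
Conditions: POCl3, DMF, 0 °C then 90 °C; ice-water
Reagents that add atoms: N,N-dimethylformamide CN(C)C=O; water O
Why: Vilsmeier–Haack formylation, in which the chloroiminium ion should attack the carbon para to one methoxy group, ortho to the other and next to bromine rather than the carbon between the two methoxy groups, and water hydrolyses iminium salt 2 to the aldehyde.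

Step 2
Reactants: 3 2-bromo-4,6-dimethoxybenzaldehyde
Product: 4 2-bromo-6-hydroxy-4-methoxybenzaldehyde
Conditions: BCl3, CH2Cl2, −78 °C to 0 °C; water
Reagents that add atoms: none
Why: Chelation-controlled Lewis acid ether cleavage, in which boron bridges the formyl oxygen and the ortho methoxy oxygen so that chloride removes only that methyl group and the para methoxy group stays.

Step 3
Reactants: 4 2-bromo-6-hydroxy-4-methoxybenzaldehyde; 5 4-methoxybenzyl chloride
Product: 6 2-bromo-4-methoxy-6-[(4-methoxybenzyl)oxy]benzaldehyde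
Conditions: K2CO3, KI (cat.), DMF, 60 °C
Reagents that add atoms: none
Why: Williamson ether synthesis (SN2 of the phenoxide on the benzylic chloride), which places the future C2 carbon with its 4-methoxyphenyl ring on the ring A oxygen.

Step 4
Reactants: 7 4-bromo-2-methoxyphenol; 5 4-methoxybenzyl chloride
Product: 8 4-bromo-2-methoxy-1-[(4-methoxybenzyl)oxy]benzene
Conditions: K2CO3, KI (cat.), DMF, 60 °C
Reagents that add atoms: none
Why: Williamson ether synthesis; the 4-methoxybenzyl (PMB) ether masks the ring B phenol through the organometallic, hydrazine and carbene steps and is later removed by acid without loss of methyl ethers.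

Step 5
Reactants: 8 4-bromo-2-methoxy-1-[(4-methoxybenzyl)oxy]benzene; 6 2-bromo-4-methoxy-6-[(4-methoxybenzyl)oxy]benzaldehyde
Product: 10 {2-bromo-4-methoxy-6-[(4-methoxybenzyl)oxy]phenyl}{3-methoxy-4-[(4-methoxybenzyl)oxy]phenyl}methanol (racemic), via arylmagnesium bromide 9 (not isolated)
Conditions: Mg, I2 (cat.), THF, 50 °C; then 6, THF, 0 °C; water
Reagents that add atoms: none
Why: Grignard formation and 1,2-addition to the aldehyde, which is far faster than halogen–magnesium exchange with the aryl bromide of 6; the carbinol centre is racemic and is removed in step 6.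

Step 6
Reactants: 10 diaryl carbinol
Product: 11 {2-bromo-4-methoxy-6-[(4-methoxybenzyl)oxy]phenyl}{3-methoxy-4-[(4-methoxybenzyl)oxy]phenyl}methanone
Conditions: Dess–Martin periodinane, CH2Cl2, rt
Reagents that add atoms: none
Why: Dess–Martin oxidation of a doubly benzylic secondary alcohol to the diaryl ketone, under conditions that leave PMB ethers and the aryl bromide untouched.

Step 7
Reactants: 11 diaryl ketone
Product: 12 hydrazone of ketone 11 (E/Z mixture)
Conditions: N2H4·H2O (excess), AcOH (cat.), EtOH, 90 °C, sealed tube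
Reagents that add atoms: hydrazine hydrate NN.O
Why: Acid-catalysed condensation to the hydrazone, with excess hydrazine and heat chosen to overcome the two ortho substituents and to suppress azine formation.

Step 8
Reactants: 12 hydrazone
Product: 14 (2R,3S)-4-bromo-6-methoxy-3-{3-methoxy-4-[(4-methoxybenzyl)oxy]phenyl}-2-(4-methoxyphenyl)-2,3-dihydrobenzofuran (cis), via diaryldiazomethane 13 (not isolated)
Conditions: MnO2, CH2Cl2, 0 °C, filtration; then Rh2(PTAD)4 (1 mol %; antipode chosen for the (2R,3S) product), CH2Cl2, −20 °C to rt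
Reagents that add atoms: none
Why: MnO2 dehydrogenates the hydrazone to diaryldiazomethane 13, and the chiral dirhodium tetracarboxylate converts it into a donor/donor carbene that undergoes intramolecular 1,5 C–H insertion into the p-methoxybenzylic ether C–H, forming C2–C3 and the furan ring; the catalyst selects the carbene face and so sets C3 (S), and the concerted insertion places the two aryl groups cis, giving C2 (R).

Step 9
Reactants: 14 cis dihydrobenzofuran PMB ether
Product: 16 4-[(2S,3S)-4-bromo-6-methoxy-2-(4-methoxyphenyl)-2,3-dihydrobenzofuran-3-yl]-2-methoxyphenol (trans), via cis phenol 15 (not isolated)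
Conditions: TFA, anisole, CH2Cl2, 0 °C to rt
Reagents that add atoms: none
Why: Acidolysis and acid-mediated epimerisation: TFA cleaves the aryl PMB ether (anisole traps the PMB cation) and reversibly ionises the benzylic C2–O1 bond to a 4-methoxybenzylic cation, so cis phenol 15 equilibrates to the more stable trans isomer, C2 becoming S under thermodynamic control while C3 is not involved.

Step 10
Reactants: 16 trans bromo phenol; 17 pterostilbene, (E)-4-[2-(3,5-dimethoxyphenyl)ethenyl]phenol
Product: 19 (2S,3S)-4-bromo-3-[(2R,3R)-3-(3,5-dimethoxyphenyl)-2-(4-hydroxyphenyl)-7-methoxy-2,3-dihydrobenzofuran-5-yl]-6-methoxy-2-(4-methoxyphenyl)-2,3-dihydrobenzofuran, via quinone methide 18 (not isolated)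
Conditions: Ag2O, acetone–CH2Cl2, rt, dark, argon, 17 (3 equiv) added slowly; preparative HPLC
Reagents that add atoms: none
Why: Ag2O takes one electron and a proton from each phenol; the radical of 17 carries spin on the stilbene carbon next to the 3,5-dimethoxyphenyl ring and the ring B radical of 16 on its single free ortho carbon, and their combination forms C3'–C3a', the dienone then tautomerising to p-quinone methide phenol 18. The closest known reaction type is the oxidative 8–5 coupling of 4-hydroxystilbenes and 4-hydroxycinnamates, with themselves or with guaiacyl phenols, to trans-phenylcoumarans, as in lignan and oligostilbene formation. The ring is closed by 5-exo-trig conjugate addition of the ring B hydroxyl oxygen (O1') to the quinone methide carbon C2', which restores the 4-hydroxyphenyl ring. C3' is fixed in the radical combination with no bias from the remote C3 centre, so both configurations are expected, whereas C2' should end trans to C3' because the quinone methide addition is reversible and the trans ring is the more stable; the (2'R,3'R) and (2'S,3'S) trans diastereomers are therefore separated by preparative HPLC and the former is taken on. Site selectivity on ring B is secured by the substrate, since the para position of its phenol carries C3 and the other ortho position carries OMe, and cross-selectivity is favoured by the slow addition of an excess of cheap 17, so that each ring B radical meets a stilbene radical and the dehydrodimer of 17 is the accepted by-product. Chemoselectivity rests on 16 having no second free phenol and no stilbene, the C4 bromine and the methyl ethers being inert to Ag2O.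

Step 11
Reactants: 19 coupled pentamethyl ether
Product: 20 (2S,3S)-4-bromo-3-[(2R,3R)-3-(3,5-dihydroxyphenyl)-7-hydroxy-2-(4-hydroxyphenyl)-2,3-dihydrobenzofuran-5-yl]-2-(4-hydroxyphenyl)-2,3-dihydrobenzofuran-6-ol
Conditions: BBr3, CH2Cl2, −78 °C to rt; ice-water
Reagents that add atoms: none
Why: Lewis acid cleavage of the five aryl methyl ethers; the benzylic C2–O1 and C2'–O1' bonds may open reversibly but should reclose to the trans rings, and with bromine in place of a styryl group at C4 there is no alkene to trap a benzylic cation.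

Step 12
Reactants: 20 hexaphenol
Product: 21 hexaacetate of 20
Conditions: Ac2O, pyridine, DMAP (cat.), rt
Reagents that add atoms: acetic anhydride CC(=O)OC(C)=O
Why: DMAP-catalysed acetylation of all six phenols should give a stable, chromatographable and less electron-rich aryl bromide for the palladium step.

Step 13
Reactants: 21 hexaacetate; 22 4-acetoxystyrene
Product: 23 heptaacetate of the target
Conditions: Pd(OAc)2 (10 mol %), P(o-tol)3, Et3N, DMF, 100 °C
Reagents that add atoms: none
Why: Mizoroki–Heck reaction: oxidative addition of the C4–Br bond to zerovalent palladium, syn carbopalladation of the styrene at its terminal carbon and syn β-hydride elimination should give the E-alkene, and aryl acetates tolerate Et3N.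

Step 14
Reactants: 23 heptaacetate
Product: 24 target, (2S,3S)-3-[(2R,3R)-3-(3,5-dihydroxyphenyl)-7-hydroxy-2-(4-hydroxyphenyl)-2,3-dihydrobenzofuran-5-yl]-2-(4-hydroxyphenyl)-4-[(E)-2-(4-hydroxyphenyl)ethenyl]-2,3-dihydrobenzofuran-6-ol
Conditions: K2CO3 (cat.), MeOH, argon, 0 °C; AcOH
Reagents that add atoms: none
Why: Base-catalysed transesterification of the seven aryl acetates to methyl acetate, under mild conditions that should leave the alkene and the four stereocentres untouched.

**Compound list**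

1 | 1-bromo-3,5-dimethoxybenzene | COc1cc(Br)cc(OC)c1 | starting material
2 | [(2-bromo-4,6-dimethoxyphenyl)methylidene]dimethylammonium dichlorophosphate | COc1cc(OC)c(C=[N+](C)C)c(Br)c1.[O-]P(=O)(Cl)Cl | intermediate
3 | 2-bromo-4,6-dimethoxybenzaldehyde | COc1cc(OC)c(C=O)c(Br)c1 | intermediate
4 | 2-bromo-6-hydroxy-4-methoxybenzaldehyde | COc1cc(O)c(C=O)c(Br)c1 | intermediate
5 | 4-methoxybenzyl chloride | COc1ccc(CCl)cc1 | starting material
6 | 2-bromo-4-methoxy-6-[(4-methoxybenzyl)oxy]benzaldehyde | COc1ccc(COc2cc(OC)cc(Br)c2C=O)cc1 | intermediate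
7 | 4-bromo-2-methoxyphenol | COc1cc(Br)ccc1O | starting material
8 | 4-bromo-2-methoxy-1-[(4-methoxybenzyl)oxy]benzene | COc1ccc(COc2ccc(Br)cc2OC)cc1 | intermediate
9 | {3-methoxy-4-[(4-methoxybenzyl)oxy]phenyl}magnesium bromide | COc1ccc(COc2ccc([Mg]Br)cc2OC)cc1 | intermediate
10 | {2-bromo-4-methoxy-6-[(4-methoxybenzyl)oxy]phenyl}{3-methoxy-4-[(4-methoxybenzyl)oxy]phenyl}methanol (racemic) | COc1ccc(COc2cc(OC)cc(Br)c2C(O)c2ccc(OCc3ccc(OC)cc3)c(OC)c2)cc1 | intermediate
11 | {2-bromo-4-methoxy-6-[(4-methoxybenzyl)oxy]phenyl}{3-methoxy-4-[(4-methoxybenzyl)oxy]phenyl}methanone | COc1ccc(COc2cc(OC)cc(Br)c2C(=O)c2ccc(OCc3ccc(OC)cc3)c(OC)c2)cc1 | intermediate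
12 | hydrazone of 11 (E/Z mixture) | COc1ccc(COc2cc(OC)cc(Br)c2C(=NN)c2ccc(OCc3ccc(OC)cc3)c(OC)c2)cc1 | intermediate
13 | 1-bromo-2-(diazo{3-methoxy-4-[(4-methoxybenzyl)oxy]phenyl}methyl)-5-methoxy-3-[(4-methoxybenzyl)oxy]benzene | COc1ccc(COc2cc(OC)cc(Br)c2C(=[N+]=[N-])c2ccc(OCc3ccc(OC)cc3)c(OC)c2)cc1 | intermediate
14 | (2R,3S)-4-bromo-6-methoxy-3-{3-methoxy-4-[(4-methoxybenzyl)oxy]phenyl}-2-(4-methoxyphenyl)-2,3-dihydrobenzofuran (cis) | Brc1cc(OC)cc2c1[C@H](c1ccc(OCc3ccc(OC)cc3)c(OC)c1)[C@H](c1ccc(OC)cc1)O2 | intermediate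
15 | 4-[(2R,3S)-4-bromo-6-methoxy-2-(4-methoxyphenyl)-2,3-dihydrobenzofuran-3-yl]-2-methoxyphenol (cis) | Brc1cc(OC)cc2c1[C@H](c1ccc(O)c(OC)c1)[C@H](c1ccc(OC)cc1)O2 | intermediate
16 | 4-[(2S,3S)-4-bromo-6-methoxy-2-(4-methoxyphenyl)-2,3-dihydrobenzofuran-3-yl]-2-methoxyphenol (trans) | Brc1cc(OC)cc2c1[C@H](c1ccc(O)c(OC)c1)[C@@H](c1ccc(OC)cc1)O2 | intermediate
17 | pterostilbene, (E)-4-[2-(3,5-dimethoxyphenyl)ethenyl]phenol | COc1cc(/C=C/c2ccc(O)cc2)cc(OC)c1 | starting material
18 | 4-{(2R)-2-(3,5-dimethoxyphenyl)-2-[5-((2S,3S)-4-bromo-6-methoxy-2-(4-methoxyphenyl)-2,3-dihydrobenzofuran-3-yl)-2-hydroxy-3-methoxyphenyl]ethylidene}cyclohexa-2,5-dien-1-one | Brc1cc(OC)cc2c1[C@H](c1cc(OC)c(O)c(c1)[C@@H](c1cc(OC)cc(OC)c1)C=C1C=CC(=O)C=C1)[C@@H](c1ccc(OC)cc1)O2 | intermediate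
19 | (2S,3S)-4-bromo-3-[(2R,3R)-3-(3,5-dimethoxyphenyl)-2-(4-hydroxyphenyl)-7-methoxy-2,3-dihydrobenzofuran-5-yl]-6-methoxy-2-(4-methoxyphenyl)-2,3-dihydrobenzofuran | Brc1cc(OC)cc2c1[C@H](c1cc(OC)c3c(c1)[C@@H](c1cc(OC)cc(OC)c1)[C@H](c1ccc(O)cc1)O3)[C@@H](c1ccc(OC)cc1)O2 | intermediate
20 | (2S,3S)-4-bromo-3-[(2R,3R)-3-(3,5-dihydroxyphenyl)-7-hydroxy-2-(4-hydroxyphenyl)-2,3-dihydrobenzofuran-5-yl]-2-(4-hydroxyphenyl)-2,3-dihydrobenzofuran-6-ol | Brc1cc(O)cc2c1[C@H](c1cc(O)c3c(c1)[C@@H](c1cc(O)cc(O)c1)[C@H](c1ccc(O)cc1)O3)[C@@H](c1ccc(O)cc1)O2 | intermediate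
21 | hexaacetate of 20 | Brc1cc(OC(C)=O)cc2c1[C@H](c1cc(OC(C)=O)c3c(c1)[C@@H](c1cc(OC(C)=O)cc(OC(C)=O)c1)[C@H](c1ccc(OC(C)=O)cc1)O3)[C@@H](c1ccc(OC(C)=O)cc1)O2 | intermediate
22 | 4-acetoxystyrene (4-ethenylphenyl acetate) | C=Cc1ccc(OC(C)=O)cc1 | starting material
23 | heptaacetate of 24 | CC(=O)Oc1ccc(/C=C/c2cc(OC(C)=O)cc3c2[C@H](c2cc(OC(C)=O)c4c(c2)[C@@H](c2cc(OC(C)=O)cc(OC(C)=O)c2)[C@H](c2ccc(OC(C)=O)cc2)O4)[C@@H](c2ccc(OC(C)=O)cc2)O3)cc1 | intermediate
24 | (2S,3S)-3-[(2R,3R)-3-(3,5-dihydroxyphenyl)-7-hydroxy-2-(4-hydroxyphenyl)-2,3-dihydrobenzofuran-5-yl]-2-(4-hydroxyphenyl)-4-[(E)-2-(4-hydroxyphenyl)ethenyl]-2,3-dihydrobenzofuran-6-ol | Oc1ccc(/C=C/c2cc(O)cc3c2[C@H](c2cc(O)c4c(c2)[C@@H](c2cc(O)cc(O)c2)[C@H](c2ccc(O)cc2)O4)[C@@H](c2ccc(O)cc2)O3)cc1 | target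

**Step count and risks**

Total step count: 14. Longest linear sequence: 13 steps (steps 1 to 3 and 5 to 14, from 1); step 4 is a one-step branch.

Step 10 (key step). Three processes may defeat it:
- homo-coupling of the stilbene radical outrunning the cross-coupling;
- loss of the C3 hydrogen from the ring B radical, giving a quinone methide and erasing the C3 centre;
- the unbiased face selection at C3', which leaves at best half of the coupled material with the required configuration.

The fallback builds dihydrobenzofuran 2 by a second catalyst-controlled carbene C–H insertion, setting out from 16 and returning at 20. Magnesium-mediated ortho-formylation of 16 (MgCl2, Et3N, paraformaldehyde, MeCN, reflux) should give salicylaldehyde F1, and alkylation with 5 (K2CO3, DMF) the 4-methoxybenzyl ether F2. Commercial 3,5-dimethoxyphenylmagnesium chloride adds to give carbinol F3, which Dess–Martin periodinane oxidises to ketone F4. Hydrazine hydrate gives hydrazone F5, MnO2 the diazo compound F6, and Rh2(PTAD)4 (antipode chosen in a trial run) the cis dihydrobenzofuran F7 with C3' (R). TFA in CH2Cl2 equilibrates C2' to the trans hexamethyl ether F8, and BBr3 cleaves its six methyl ethers to 20. Both new centres are then under catalyst and thermodynamic control and no diastereomer has to be discarded.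

Step 8. The two ortho substituents (bromine and the benzyloxy group) may slow carbene formation or insertion, allow azine formation, or twist ring A enough to erode face selection. The fallback assembles dihydrobenzofuran 1 without a carbene, by [4+1] annulation of an ortho-quinone methide with a sulfur ylide followed by resolution, setting out from 4 (with Grignard reagent 9) and returning at 16. Two equivalents of 9 add to 4 to give o-hydroxybenzhydrol F9, which p-toluenesulfinic acid in CH2Cl2 converts into sulfone F10. Sulfonium salt F11 is made from 5 and dimethyl sulfide. Cs2CO3 in CH2Cl2 eliminates sulfinate from F10 to ortho-quinone methide F12; the ylide of F11 adds to its exocyclic carbon and the phenoxide displaces dimethyl sulfide, closing the ring as the racemic trans dihydrobenzofuran F13, so no epimerisation is needed. Preparative HPLC on a chiral stationary phase gives the (2S,3S) enantiomer F14, and TFA with anisole removes the PMB group to give 16.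

Step 13. Oxidative addition at the hindered C4–Br bond of a large polyacetate may be sluggish, with protodebromination and acetate loss on prolonged heating. The fallback moves the styrylation ahead of the coupling, setting out from 16 and returning at 24. Heck reaction of 16 with 4-methoxystyrene (Pd(OAc)2, P(o-tol)3, Et3N, DMF, 100 °C) should give stilbene phenol F15. Ag2O coupling with 17 as in step 10 passes through quinone methide F16 and gives, after separation of the diastereomers, hexamethyl ether F17. Its six methyl ethers are cleaved with BCl3 and n-Bu4NI in CH2Cl2 at −78 °C to 0 °C, a milder reagent pair than BBr3, chosen because the stilbene now sits next to the ionisable C2–O1 bond; this gives 24.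

**Further compounds**

F1 | step 10 | 5-[(2S,3S)-4-bromo-6-methoxy-2-(4-methoxyphenyl)-2,3-dihydrobenzofuran-3-yl]-2-hydroxy-3-methoxybenzaldehyde | Brc1cc(OC)cc2c1[C@H](c1cc(OC)c(O)c(C=O)c1)[C@@H](c1ccc(OC)cc1)O2
F2 | step 10 | 5-[(2S,3S)-4-bromo-6-methoxy-2-(4-methoxyphenyl)-2,3-dihydrobenzofuran-3-yl]-3-methoxy-2-[(4-methoxybenzyl)oxy]benzaldehyde | Brc1cc(OC)cc2c1[C@H](c1cc(OC)c(OCc3ccc(OC)cc3)c(C=O)c1)[C@@H](c1ccc(OC)cc1)O2
F3 | step 10 | {5-[(2S,3S)-4-bromo-6-methoxy-2-(4-methoxyphenyl)-2,3-dihydrobenzofuran-3-yl]-3-methoxy-2-[(4-methoxybenzyl)oxy]phenyl}(3,5-dimethoxyphenyl)methanol (both carbinol epimers) | Brc1cc(OC)cc2c1[C@H](c1cc(OC)c(OCc3ccc(OC)cc3)c(C(O)c3cc(OC)cc(OC)c3)c1)[C@@H](c1ccc(OC)cc1)O2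
F4 | step 10 | {5-[(2S,3S)-4-bromo-6-methoxy-2-(4-methoxyphenyl)-2,3-dihydrobenzofuran-3-yl]-3-methoxy-2-[(4-methoxybenzyl)oxy]phenyl}(3,5-dimethoxyphenyl)methanone | Brc1cc(OC)cc2c1[C@H](c1cc(OC)c(OCc3ccc(OC)cc3)c(C(=O)c3cc(OC)cc(OC)c3)c1)[C@@H](c1ccc(OC)cc1)O2
F5 | step 10 | hydrazone of F4 | Brc1cc(OC)cc2c1[C@H](c1cc(OC)c(OCc3ccc(OC)cc3)c(C(=NN)c3cc(OC)cc(OC)c3)c1)[C@@H](c1ccc(OC)cc1)O2
F6 | step 10 | diazo compound from F5 | Brc1cc(OC)cc2c1[C@H](c1cc(OC)c(OCc3ccc(OC)cc3)c(C(=[N+]=[N-])c3cc(OC)cc(OC)c3)c1)[C@@H](c1ccc(OC)cc1)O2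
F7 | step 10 | (2S,3S)-4-bromo-3-[(2S,3R)-3-(3,5-dimethoxyphenyl)-7-methoxy-2-(4-methoxyphenyl)-2,3-dihydrobenzofuran-5-yl]-6-methoxy-2-(4-methoxyphenyl)-2,3-dihydrobenzofuran (cis in dihydrobenzofuran 2) | Brc1cc(OC)cc2c1[C@H](c1cc(OC)c3c(c1)[C@@H](c1cc(OC)cc(OC)c1)[C@@H](c1ccc(OC)cc1)O3)[C@@H](c1ccc(OC)cc1)O2
F8 | step 10 | (2S,3S)-4-bromo-3-[(2R,3R)-3-(3,5-dimethoxyphenyl)-7-methoxy-2-(4-methoxyphenyl)-2,3-dihydrobenzofuran-5-yl]-6-methoxy-2-(4-methoxyphenyl)-2,3-dihydrobenzofuran (trans in both rings) | Brc1cc(OC)cc2c1[C@H](c1cc(OC)c3c(c1)[C@@H](c1cc(OC)cc(OC)c1)[C@H](c1ccc(OC)cc1)O3)[C@@H](c1ccc(OC)cc1)O2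
F9 | step 8 | 3-bromo-2-(hydroxy{3-methoxy-4-[(4-methoxybenzyl)oxy]phenyl}methyl)-5-methoxyphenol (racemic) | COc1ccc(COc2ccc(C(O)c3c(O)cc(OC)cc3Br)cc2OC)cc1
F10 | step 8 | 3-bromo-5-methoxy-2-({3-methoxy-4-[(4-methoxybenzyl)oxy]phenyl}(4-methylbenzenesulfonyl)methyl)phenol (racemic) | COc1ccc(COc2ccc(C(c3c(O)cc(OC)cc3Br)S(=O)(=O)c3ccc(C)cc3)cc2OC)cc1
F11 | step 8 | (4-methoxybenzyl)dimethylsulfonium chloride | COc1ccc(C[S+](C)C)cc1.[Cl-]
F12 | step 8 | 3-bromo-5-methoxy-2-({3-methoxy-4-[(4-methoxybenzyl)oxy]phenyl}methylidene)cyclohexa-3,5-dien-1-one (ortho-quinone methide) | COc1ccc(COc2ccc(C=C3C(=O)C=C(OC)C=C3Br)cc2OC)cc1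
F13 | step 8 | racemic trans-4-bromo-6-methoxy-3-{3-methoxy-4-[(4-methoxybenzyl)oxy]phenyl}-2-(4-methoxyphenyl)-2,3-dihydrobenzofuran | COc1ccc(COc2ccc(C3c4c(Br)cc(OC)cc4OC3c3ccc(OC)cc3)cc2OC)cc1
F14 | step 8 | (2S,3S)-4-bromo-6-methoxy-3-{3-methoxy-4-[(4-methoxybenzyl)oxy]phenyl}-2-(4-methoxyphenyl)-2,3-dihydrobenzofuran | Brc1cc(OC)cc2c1[C@H](c1ccc(OCc3ccc(OC)cc3)c(OC)c1)[C@@H](c1ccc(OC)cc1)O2
F15 | step 13 | 2-methoxy-4-{(2S,3S)-6-methoxy-2-(4-methoxyphenyl)-4-[(E)-2-(4-methoxyphenyl)ethenyl]-2,3-dihydrobenzofuran-3-yl}phenol | COc1ccc(/C=C/c2cc(OC)cc3c2[C@H](c2cc(OC)c(O)cc2)[C@@H](c2ccc(OC)cc2)O3)cc1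
F16 | step 13 | p-quinone methide from F15 and 17 (analogue of 18 with the 4-methoxystyryl group on C4) | COc1ccc(/C=C/c2cc(OC)cc3c2[C@H](c2cc(OC)c(O)c(c2)[C@@H](c2cc(OC)cc(OC)c2)C=C2C=CC(=O)C=C2)[C@@H](c2ccc(OC)cc2)O3)cc1
F17 | step 13 | 4-{(2R,3R)-3-(3,5-dimethoxyphenyl)-7-methoxy-5-[(2S,3S)-6-methoxy-2-(4-methoxyphenyl)-4-((E)-2-(4-methoxyphenyl)ethenyl)-2,3-dihydrobenzofuran-3-yl]-2,3-dihydrobenzofuran-2-yl}phenol | COc1ccc(/C=C/c2cc(OC)cc3c2[C@H](c2cc(OC)c4c(c2)[C@@H](c2cc(OC)cc(OC)c2)[C@H](c2ccc(O)cc2)O4)[C@@H](c2ccc(OC)cc2)O3)cc1
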